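**Strategy.** Ring B is not carved from a resorcinol but assembled from two open-chain partners: its four adjacent substituents (the C1' carbon arm, O2', the C3' chain, O4') map onto a vinylketene and a chain-bearing siloxyalkyne. Irradiating an α-diazo vinyl ketone sets off Wolff rearrangement, [2+2] addition, four-electron ring opening and 6π closure, forming C3'–C4', C1'–C2' and C4'–C5' and giving the arylacetate with O2' silylated and O4' free in one operation. The precursors are methyl 3-diazo-4-oxohex-5-enoate and a triisopropylsiloxyalkyne carrying the hydrated geranyl chain. Ring A, C2 and the C3 stereocentre follow by auxiliary-controlled aryloxymethylation and Friedel–Crafts closure of ring C.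

Key step: step 8

Remark: isoflavanone numbering is used (rings A and C: O1, C2, C3, C4, C4a to C8a; ring B: C1' to C6'); the stereocentre in the SMILES is read as 3S (CIP order C4 > C2 > C1' > H).

Abbreviations used in names: R* = (2E)-3,7-dimethyl-7-(triethylsilyloxy)oct-2-en-1-yl; Ar* = 3-R*-2,4-bis(triisopropylsilyloxy)phenyl.

**Route**

Step 1
Reactants: 1 geranyl acetate
Product: 4 (2E)-3,7-dimethyloct-2-ene-1,7-diol, via organomercurial acetate 2 (not isolated), via hydroxy acetate 3 (not isolated)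
Conditions: Hg(OAc)2, THF/H2O, rt; NaBH4, aq NaOH, 0 °C; then MeOH, rt
Reagents that add atoms: water, O
Why: Oxymercuration–demercuration, in which Hg(OAc)2 adds to the more electron-rich 6,7-alkene (the 2,3-alkene is deactivated by the allylic acetoxy group) with Markovnikov capture of water, NaBH4 removes mercury, and the alkaline methanolic medium then saponifies the acetate without touching the E-2,3-alkene.

Step 2
Reactants: 4 (2E)-3,7-dimethyloct-2-ene-1,7-diol
Product: 5 (6E)-8-bromo-2,6-dimethyloct-6-en-2-ol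
Conditions: NBS, Me2S, CH2Cl2, −20 → 0 °C
Reagents that add atoms: N-bromosuccinimide, O=C1CCC(=O)N1Br
Why: Corey–Kim halogenation, in which the bromodimethylsulfonium reagent activates only the primary allylic hydroxyl and bromide displaces the alkoxysulfonium group at C1 without allylic shift, so the tertiary alcohol and the E geometry should survive.

Step 3
Reactants: 5 (6E)-8-bromo-2,6-dimethyloct-6-en-2-ol
Product: 6 {[(6E)-8-bromo-2,6-dimethyloct-6-en-2-yl]oxy}triethylsilane
Conditions: Et3SiOTf, 2,6-lutidine, CH2Cl2, −78 → 0 °C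
Reagents that add atoms: triethylsilyl trifluoromethanesulfonate, CC[Si](CC)(CC)OS(=O)(=O)C(F)(F)F
Why: Silylation of a tertiary alcohol with a silyl triflate and a hindered pyridine base, conditions under which the allylic bromide is not displaced, so the hydroxyl can later neither capture a ketene nor ionise.

Step 4
Reactants: 6 {[(6E)-8-bromo-2,6-dimethyloct-6-en-2-yl]oxy}triethylsilane
Product: 7 {[(6E)-2,6-dimethyldec-6-en-9-yn-2-yl]oxy}triethylsilane
Conditions: HC≡CMgBr (excess), CuBr·SMe2 (cat.), THF, 0 °C → rt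
Reagents that add atoms: ethynylmagnesium bromide, C#C[Mg]Br
Why: Copper-catalysed substitution of a primary allylic bromide by an alkynyl Grignard reagent should occur at the unhindered α-carbon (γ-attack would build a quaternary centre), giving the skipped enyne with the alkene geometry retained, while excess acetylide suppresses double allylation.

Step 5
Reactants: 7 {[(6E)-2,6-dimethyldec-6-en-9-yn-2-yl]oxy}triethylsilane
Product: 10 triisopropyl{[(4E)-5,9-dimethyl-9-(triethylsilyloxy)dec-4-en-1-yn-1-yl]oxy}silane, via lithium acetylide 8 (not isolated), via lithium ynolate 9 (not isolated)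
Conditions: n-BuLi, THF, −78 °C; t-BuOOLi (from t-BuOOH, LiN(SiMe3)2), −78 → 0 °C; i-Pr3SiOTf, −78 °C
Reagents that add atoms: lithium tert-butyl peroxide, CC(C)(C)OO[Li]; triisopropylsilyl trifluoromethanesulfonate, CC(C)[Si](OS(=O)(=O)C(F)(F)F)(C(C)C)C(C)C
Why: Electrophilic oxygen transfer from lithium tert-butyl peroxide to the lithium acetylide gives the ynolate, which the bulky silyl triflate traps on oxygen (ynolate O-silylation), and since the doubly activated C3 methylene is far less acidic than the alkyne C–H the skipped enyne should not isomerise.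

Step 6
Reactants: 11 methyl 4-chloro-4-oxobutanoate
Product: 12 methyl 4-oxohex-5-enoate
Conditions: Bu3SnCH=CH2, PdCl2(PPh3)2 (cat.), THF, 50 °C
Reagents that add atoms: tributyl(vinyl)stannane, C=C[Sn](CCCC)(CCCC)CCCC
Why: Stille acylation of an acid chloride with a vinylstannane gives the vinyl ketone under neutral conditions that spare the methyl ester.

Step 7
Reactants: 12 methyl 4-oxohex-5-enoate
Product: 15 methyl 3-diazo-4-oxohex-5-enoate, via lithium dienolate 13 (not isolated), via trifluoroacetyl diketone 14 (not isolated)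
Conditions: 12 added to LiN(SiMe3)2, THF, −78 °C; CF3CO2CH2CF3; aq HCl work-up; then 4-AcNHC6H4SO2N3, Et3N, H2O, MeCN, rt
Reagents that add atoms: 4-acetamidobenzenesulfonyl azide, CC(=O)Nc1ccc(cc1)S(=O)(=O)N=[N+]=[N-]
Why: Detrifluoroacetylative diazo transfer, in which kinetic deprotonation at C3 (the only enolisable ketone position, far more acidic than the ester α-carbon) and Claisen trifluoroacetylation activate that carbon, and the sulfonyl azide then delivers N2 with loss of the trifluoroacetyl group.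

Step 8
Reactants: 15 methyl 3-diazo-4-oxohex-5-enoate; 10 triisopropyl{[(4E)-5,9-dimethyl-9-(triethylsilyloxy)dec-4-en-1-yn-1-yl]oxy}silane
Product: 20 methyl 2-[4-hydroxy-3-R*-2-(triisopropylsilyloxy)phenyl]acetate, via vinylketene 16 (not isolated), via vinylcyclobutenone 17 (not isolated), via dienylketene 18 (not isolated), via cyclohexadienone 19 (not isolated)
Conditions: 15 (1.3 equiv, added slowly), hν (254 nm), ClCH2CH2Cl, rt; then 80 °C
Reagents that add atoms: none
Why: Irradiation expels N2 and triggers Wolff rearrangement with migration of the vinyl group to give vinylketene 16, whose electrophilic ketene carbon is attacked by the nucleophilic chain-bearing carbon of siloxyalkyne 10 in a [2+2] cycloaddition to 4-vinylcyclobutenone 17, which opens on warming by 4π electrocyclic cleavage to dienylketene 18. This is the Danheiser benzannulation in its diazo ketone variant with a siloxyalkyne. Ring B closes by thermal disrotatory 6π electrocyclisation of 18 between the ketene carbon and the vinyl terminus (C4'–C5'), and tautomerisation of cyclohexadienone 19 gives the phenol. No stereocentre is formed and the E-alkene is a spectator. The regioselectivity the step needs is secured by the polarisation of the ynol ether (chain-bearing carbon to the ketene carbonyl carbon, oxygen-bearing carbon to the ketene α-carbon), which places the chain at C3' between the free O4'–H and the silylated O2' and the acetate arm at C1'. Chemoselectivity rests on the siloxyalkyne being far more ketenophilic than the isolated trisubstituted alkene and on the tertiary hydroxyl being silylated so that it cannot capture the ketene.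

Step 9
Reactants: 20 methyl 2-[4-hydroxy-3-R*-2-(triisopropylsilyloxy)phenyl]acetate
Product: 21 methyl 2-Ar*-acetate
Conditions: i-Pr3SiCl, imidazole, DMF, rt
Reagents that add atoms: triisopropylsilyl chloride, CC(C)[Si](Cl)(C(C)C)C(C)C
Why: Standard phenol silylation, with the triisopropylsilyl group chosen so that all phenol ethers should survive the later peroxide hydrolysis and fall together in the final fluoride step.

Step 10
Reactants: 21 methyl 2-Ar*-acetate
Product: 23 2-Ar*-acetic acid, via trimethylstannyl ester 22 (not isolated)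
Conditions: Me3SnOH, ClCH2CH2Cl, 80 °C; cold dilute HCl wash
Reagents that add atoms: trimethyltin hydroxide, C[Sn](C)(C)O
Why: Me3SnOH-mediated methyl ester cleavage is a near-neutral hydroxide transfer that should leave the aryl silyl ethers (endangered by aqueous LiOH) and the tertiary silyl ether intact.

Step 11
Reactants: 23 2-Ar*-acetic acid; 24 (4R)-4-benzyl-1,3-oxazolidin-2-one
Product: 26 (4R)-4-benzyl-3-(2-Ar*-acetyl)-1,3-oxazolidin-2-one, via mixed pivalic anhydride 25 (not isolated)
Conditions: t-BuCOCl, Et3N, THF, −20 °C; then 24, LiCl, rt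
Reagents that add atoms: none
Why: N-Acylation of the oxazolidinone through the mixed pivalic anhydride under LiCl/Et3N activation is the standard entry to arylacetyl imides and exposes the acidic benzylic position to no strong base.

Step 12
Reactants: 27 phloroglucinol
Product: 28 3,5-bis(triisopropylsilyloxy)phenol
Conditions: i-Pr3SiCl (2 equiv), imidazole, DMF, 0 °C → rt
Reagents that add atoms: triisopropylsilyl chloride, CC(C)[Si](Cl)(C(C)C)C(C)C
Why: Statistical silylation of three equivalent phenols with two equivalents of silyl chloride should give mainly the bis-ether, separable from mono- and tris-silylated material by chromatography.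

Step 13
Reactants: 28 3,5-bis(triisopropylsilyloxy)phenol
Product: 29 1-[(methylsulfanyl)methoxy]-3,5-bis(triisopropylsilyloxy)benzene
Conditions: NaH, DMF, 0 °C; ClCH2SMe, NaI (cat.), rt
Reagents that add atoms: chloromethyl methyl sulfide, CSCCl
Why: Williamson O-alkylation of the phenoxide gives the O,S-acetal, a stable storage form of the one-carbon unit that becomes C2.

Step 14
Reactants: 29 1-[(methylsulfanyl)methoxy]-3,5-bis(triisopropylsilyloxy)benzene
Product: 30 1-(chloromethoxy)-3,5-bis(triisopropylsilyloxy)benzene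
Conditions: SO2Cl2, CH2Cl2, −78 °C; cyclohexene; used crude at once
Reagents that add atoms: sulfuryl chloride, ClS(Cl)(=O)=O
Why: Chlorinolysis of the O,S-acetal, in which sulfur is chlorinated far faster than the ring at −78 °C and the chlorosulfonium ion collapses to the aryl chloromethyl ether while cyclohexene scavenges the MeSCl released; the bulky silyl ethers flanking every ring position should retard self-alkylation.

Step 15
Reactants: 26 (4R)-4-benzyl-3-(2-Ar*-acetyl)-1,3-oxazolidin-2-one; 30 1-(chloromethoxy)-3,5-bis(triisopropylsilyloxy)benzene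
Product: 32 (4R)-4-benzyl-3-{(2S)-2-Ar*-3-[3,5-bis(triisopropylsilyloxy)phenoxy]propanoyl}-1,3-oxazolidin-2-one, via sodium enolate 31 (not isolated)
Conditions: NaN(SiMe3)2, THF, −78 °C; then 30, −78 → −40 °C
Reagents that add atoms: none
Why: Evans auxiliary alkylation, in which the chelated Z-enolate is shielded on one face by the benzyl group of the (R)-auxiliary so that the highly reactive chloromethyl ether attacks the opposite face and sets the future C3 as S.

Step 16
Reactants: 32 (4R)-4-benzyl-3-{(2S)-2-Ar*-3-[3,5-bis(triisopropylsilyloxy)phenoxy]propanoyl}-1,3-oxazolidin-2-one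
Product: 34 (2S)-2-Ar*-3-[3,5-bis(triisopropylsilyloxy)phenoxy]propanoic acid, via lithium peroxycarboxylate 33 (not isolated)
Conditions: LiOH, H2O2, THF/H2O, 0 °C; Na2SO3; cold dilute HCl to pH 3–4
Reagents that add atoms: hydrogen peroxide, OO
Why: Hydroperoxide cleavage of the imide (selective attack at the exocyclic carbonyl, then sulfite reduction of the peracid) liberates the acid without enolisation, so the α-stereocentre and the β-aryloxy group should be retained and the auxiliary recovered.

Step 17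
Reactants: 34 (2S)-2-Ar*-3-[3,5-bis(triisopropylsilyloxy)phenoxy]propanoic acid
Product: 36 (3S)-3-Ar*-5,7-bis(triisopropylsilyloxy)chroman-4-one, via mixed trifluoroacetic anhydride 35 (not isolated)
Conditions: (CF3CO)2O, CH2Cl2, 0 °C; aq NaHCO3
Reagents that add atoms: none
Why: Intramolecular Friedel–Crafts acylation through the mixed trifluoroacetic anhydride, in which the phloroglucinol-type ring A is nucleophilic enough to close the six-membered ring C at either of its two equivalent positions ortho to the ether oxygen at 0 °C without a Lewis acid, conditions the silyl ethers, the isolated alkene and the α-stereocentre should tolerate.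

Step 18
Reactants: 36 (3S)-3-Ar*-5,7-bis(triisopropylsilyloxy)chroman-4-one
Product: 37 (3S)-3-{2,4-dihydroxy-3-[(2E)-7-hydroxy-3,7-dimethyloct-2-en-1-yl]phenyl}-5,7-dihydroxychroman-4-one
Conditions: HF·pyridine, pyridine, THF, 0 °C → rt
Reagents that add atoms: none
Why: Global fluoride desilylation under buffered, weakly acidic conditions should remove the four aryl silyl ethers and the tertiary silyl ether without the base-induced enolisation that racemises isoflavanones at C3 and without acid strong enough to cyclise the chain onto a phenol.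

**Compound list**

1 | geranyl acetate | CC(=O)OC/C=C(\C)CCC=C(C)C | starting material
2 | (2E)-6-(acetoxymercurio)-7-hydroxy-3,7-dimethyloct-2-en-1-yl acetate | CC(=O)OC/C=C(\C)CCC([Hg]OC(C)=O)C(C)(C)O | intermediate (not isolated)
3 | (2E)-7-hydroxy-3,7-dimethyloct-2-en-1-yl acetate | CC(=O)OC/C=C(\C)CCCC(C)(C)O | intermediate (not isolated)
4 | (2E)-3,7-dimethyloct-2-ene-1,7-diol | OC/C=C(\C)CCCC(C)(C)O | intermediate
5 | (6E)-8-bromo-2,6-dimethyloct-6-en-2-ol | BrC/C=C(\C)CCCC(C)(C)O | intermediate
6 | {[(6E)-8-bromo-2,6-dimethyloct-6-en-2-yl]oxy}triethylsilane | BrC/C=C(\C)CCCC(C)(C)O[Si](CC)(CC)CC | intermediate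
7 | {[(6E)-2,6-dimethyldec-6-en-9-yn-2-yl]oxy}triethylsilane | C#CC/C=C(\C)CCCC(C)(C)O[Si](CC)(CC)CC | intermediate
8 | lithium acetylide of 7 | [Li]C#CC/C=C(\C)CCCC(C)(C)O[Si](CC)(CC)CC | intermediate (not isolated)
9 | lithium (4E)-5,9-dimethyl-9-(triethylsilyloxy)dec-4-en-1-yn-1-olate | [Li]OC#CC/C=C(\C)CCCC(C)(C)O[Si](CC)(CC)CC | intermediate (not isolated)
10 | triisopropyl{[(4E)-5,9-dimethyl-9-(triethylsilyloxy)dec-4-en-1-yn-1-yl]oxy}silane | CC(C)[Si](C(C)C)(C(C)C)OC#CC/C=C(\C)CCCC(C)(C)O[Si](CC)(CC)CC | intermediate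
11 | methyl 4-chloro-4-oxobutanoate | COC(=O)CCC(=O)Cl | starting material
12 | methyl 4-oxohex-5-enoate | C=CC(=O)CCC(=O)OC | intermediate
13 | lithium dienolate of 12 (methyl 4-(lithiooxy)hexa-3,5-dienoate) | C=CC(O[Li])=CCC(=O)OC | intermediate (not isolated)
14 | methyl 4-oxo-3-(trifluoroacetyl)hex-5-enoate | C=CC(=O)C(CC(=O)OC)C(=O)C(F)(F)F | intermediate (not isolated)
15 | methyl 3-diazo-4-oxohex-5-enoate | C=CC(=O)C(=[N+]=[N-])CC(=O)OC | intermediate
16 | methyl 3-(oxomethylidene)pent-4-enoate (vinylketene) | C=CC(CC(=O)OC)=C=O | intermediate (not isolated)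
17 | methyl 2-[1-ethenyl-2-oxo-3-R*-4-(triisopropylsilyloxy)cyclobut-3-en-1-yl]acetate (racemic) | C=CC1(CC(=O)OC)C(=O)C(C/C=C(\C)CCCC(C)(C)O[Si](CC)(CC)CC)=C1O[Si](C(C)C)(C(C)C)C(C)C | intermediate (not isolated)
18 | methyl 3-ethenyl-6-oxo-5-R*-4-(triisopropylsilyloxy)hexa-3,5-dienoate (dienylketene) | C=CC(CC(=O)OC)=C(O[Si](C(C)C)(C(C)C)C(C)C)C(C/C=C(\C)CCCC(C)(C)O[Si](CC)(CC)CC)=C=O | intermediate (not isolated)
19 | methyl 2-[4-oxo-5-R*-6-(triisopropylsilyloxy)cyclohexa-1,5-dien-1-yl]acetate (keto tautomer of 20) | O=C1CC=C(CC(=O)OC)C(O[Si](C(C)C)(C(C)C)C(C)C)=C1C/C=C(\C)CCCC(C)(C)O[Si](CC)(CC)CC | intermediate (not isolated)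
20 | methyl 2-[4-hydroxy-3-R*-2-(triisopropylsilyloxy)phenyl]acetate | C/C(=C\Cc1c(O)ccc(CC(=O)OC)c1O[Si](C(C)C)(C(C)C)C(C)C)CCCC(C)(C)O[Si](CC)(CC)CC | intermediate
21 | methyl 2-Ar*-acetate | C/C(=C\Cc1c(O[Si](C(C)C)(C(C)C)C(C)C)ccc(CC(=O)OC)c1O[Si](C(C)C)(C(C)C)C(C)C)CCCC(C)(C)O[Si](CC)(CC)CC | intermediate
22 | trimethylstannyl 2-Ar*-acetate | C/C(=C\Cc1c(O[Si](C(C)C)(C(C)C)C(C)C)ccc(CC(=O)O[Sn](C)(C)C)c1O[Si](C(C)C)(C(C)C)C(C)C)CCCC(C)(C)O[Si](CC)(CC)CC | intermediate (not isolated)
23 | 2-Ar*-acetic acid | C/C(=C\Cc1c(O[Si](C(C)C)(C(C)C)C(C)C)ccc(CC(=O)O)c1O[Si](C(C)C)(C(C)C)C(C)C)CCCC(C)(C)O[Si](CC)(CC)CC | intermediate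
24 | (4R)-4-benzyl-1,3-oxazolidin-2-one | O=C1N[C@H](Cc2ccccc2)CO1 | starting material
25 | 2-Ar*-acetic pivalic anhydride | C/C(=C\Cc1c(O[Si](C(C)C)(C(C)C)C(C)C)ccc(CC(=O)OC(=O)C(C)(C)C)c1O[Si](C(C)C)(C(C)C)C(C)C)CCCC(C)(C)O[Si](CC)(CC)CC | intermediate (not isolated)
26 | (4R)-4-benzyl-3-(2-Ar*-acetyl)-1,3-oxazolidin-2-one | C/C(=C\Cc1c(O[Si](C(C)C)(C(C)C)C(C)C)ccc(CC(=O)N2[C@H](Cc3ccccc3)COC2=O)c1O[Si](C(C)C)(C(C)C)C(C)C)CCCC(C)(C)O[Si](CC)(CC)CC | intermediate
27 | phloroglucinol (benzene-1,3,5-triol) | Oc1cc(O)cc(O)c1 | starting material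
28 | 3,5-bis(triisopropylsilyloxy)phenol | Oc1cc(O[Si](C(C)C)(C(C)C)C(C)C)cc(O[Si](C(C)C)(C(C)C)C(C)C)c1 | intermediate
29 | 1-[(methylsulfanyl)methoxy]-3,5-bis(triisopropylsilyloxy)benzene | CSCOc1cc(O[Si](C(C)C)(C(C)C)C(C)C)cc(O[Si](C(C)C)(C(C)C)C(C)C)c1 | intermediate
30 | 1-(chloromethoxy)-3,5-bis(triisopropylsilyloxy)benzene | ClCOc1cc(O[Si](C(C)C)(C(C)C)C(C)C)cc(O[Si](C(C)C)(C(C)C)C(C)C)c1 | intermediate
31 | sodium (Z)-enolate of 26 | C/C(=C\Cc1c(O[Si](C(C)C)(C(C)C)C(C)C)ccc(/C=C(\O[Na])N2[C@H](Cc3ccccc3)COC2=O)c1O[Si](C(C)C)(C(C)C)C(C)C)CCCC(C)(C)O[Si](CC)(CC)CC | intermediate (not isolated)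
32 | (4R)-4-benzyl-3-{(2S)-2-Ar*-3-[3,5-bis(triisopropylsilyloxy)phenoxy]propanoyl}-1,3-oxazolidin-2-one | C/C(=C\Cc1c(O[Si](C(C)C)(C(C)C)C(C)C)ccc([C@H](C(=O)N2[C@H](Cc3ccccc3)COC2=O)COc2cc(O[Si](C(C)C)(C(C)C)C(C)C)cc(O[Si](C(C)C)(C(C)C)C(C)C)c2)c1O[Si](C(C)C)(C(C)C)C(C)C)CCCC(C)(C)O[Si](CC)(CC)CC | intermediate
33 | lithium (2S)-2-Ar*-3-[3,5-bis(triisopropylsilyloxy)phenoxy]propaneperoxoate | C/C(=C\Cc1c(O[Si](C(C)C)(C(C)C)C(C)C)ccc([C@H](C(=O)OO[Li])COc2cc(O[Si](C(C)C)(C(C)C)C(C)C)cc(O[Si](C(C)C)(C(C)C)C(C)C)c2)c1O[Si](C(C)C)(C(C)C)C(C)C)CCCC(C)(C)O[Si](CC)(CC)CC | intermediate (not isolated)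
34 | (2S)-2-Ar*-3-[3,5-bis(triisopropylsilyloxy)phenoxy]propanoic acid | C/C(=C\Cc1c(O[Si](C(C)C)(C(C)C)C(C)C)ccc([C@H](C(=O)O)COc2cc(O[Si](C(C)C)(C(C)C)C(C)C)cc(O[Si](C(C)C)(C(C)C)C(C)C)c2)c1O[Si](C(C)C)(C(C)C)C(C)C)CCCC(C)(C)O[Si](CC)(CC)CC | intermediate
35 | mixed anhydride of 34 and trifluoroacetic acid | C/C(=C\Cc1c(O[Si](C(C)C)(C(C)C)C(C)C)ccc([C@H](C(=O)OC(=O)C(F)(F)F)COc2cc(O[Si](C(C)C)(C(C)C)C(C)C)cc(O[Si](C(C)C)(C(C)C)C(C)C)c2)c1O[Si](C(C)C)(C(C)C)C(C)C)CCCC(C)(C)O[Si](CC)(CC)CC | intermediate (not isolated)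
36 | (3S)-3-Ar*-5,7-bis(triisopropylsilyloxy)chroman-4-one | C/C(=C\Cc1c(O[Si](C(C)C)(C(C)C)C(C)C)ccc([C@H]2COc3cc(O[Si](C(C)C)(C(C)C)C(C)C)cc(O[Si](C(C)C)(C(C)C)C(C)C)c3C2=O)c1O[Si](C(C)C)(C(C)C)C(C)C)CCCC(C)(C)O[Si](CC)(CC)CC | intermediate
37 | (3S)-3-{2,4-dihydroxy-3-[(2E)-7-hydroxy-3,7-dimethyloct-2-en-1-yl]phenyl}-5,7-dihydroxychroman-4-one | C/C(=C\Cc1c(O)ccc([C@H]2COc3cc(O)cc(O)c3C2=O)c1O)CCCC(C)(C)O | target

**Step count and risk**

Total: 18 steps (5 to the siloxyalkyne, 2 to the diazo ketone, 3 to the ring A electrophile, the key step, 7 after it). Longest linear sequence: 13 steps (steps 1–5, 8–11, 15–18).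

The three steps most likely to fail:

Step 8 (benzannulation). After loss of N2 the acyl carbene may undergo 1,2-hydrogen shift from the neighbouring CH2CO2Me group instead of vinyl migration, and the vinylketene may dimerise or acylate the phenol just formed before it meets the alkyne. The fallback builds ring B without photochemistry by aromatising a cyclohexane-1,3-dione; it sets out from bromide 6 and returns at 21. Commercial 3-ethoxycyclohex-2-en-1-one is alkylated at C6 through its kinetic enolate (LiN(i-Pr)2, THF, −78 °C; BrCH2CO2Me; Stork–Danheiser alkylation) to methyl 2-(4-ethoxy-2-oxocyclohex-3-en-1-yl)acetate F1. Brief aqueous HCl in THF hydrolyses the enol ether to methyl 2-(2,4-dioxocyclohexyl)acetate F2. C-Alkylation of the carbon between the two carbonyl groups with 6 (K2CO3, cat. LiI, acetone) should give methyl 2-(3-R*-2,4-dioxocyclohexyl)acetate F3. Double enol silylation (i-Pr3SiOTf, Et3N, CH2Cl2) should give methyl 2-[3-R*-2,4-bis(triisopropylsilyloxy)cyclohexa-1,3-dien-1-yl]acetate F4 (a double-bond isomer would aromatise to the same arene). Dehydrogenation with DDQ should then deliver arene 21, so steps 4 to 9 are no longer needed.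

Step 15 (aryloxymethylation). The electron-rich chloromethyl ether 30 may alkylate its own ring before it meets the enolate, the enolate may be alkylated on oxygen, and the ortho-silyloxy group may shift from oxygen to the enolate carbon. The fallback sets out from imide 26 and returns at 32. The sodium enolate 31 is quenched at −78 °C with monomeric formaldehyde (THF solution from cracked paraformaldehyde). This aldol hydroxymethylation occurs on the same enolate face and should give (4R)-4-benzyl-3-[(2S)-2-Ar*-3-hydroxypropanoyl]-1,3-oxazolidin-2-one F5. Mitsunobu etherification of F5 with phenol 28 (PPh3, DIAD, toluene, 0 °C) should then give 32, and steps 13 and 14 become unnecessary.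

Step 17 (ring C closure). Enolisation of the activated acyl intermediate or of the product ketone may erode the C3 configuration, and the trifluoroacetic acid released may add across the chain alkene if the reaction is prolonged. The fallback corrects the configuration after ring closure by dynamic kinetic resolution; it sets out from 36 of eroded enantiomeric purity (then free to be made under more heavily buffered acylation conditions) and returns at 36. Noyori-type asymmetric transfer hydrogenation with RuCl(p-cymene)[(S,S)-TsDPEN] in HCO2H/Et3N, under which the ketone epimerises at C3 through its enol while one enantiomer is reduced faster, should give (3S,4S)-3-Ar*-5,7-bis(triisopropylsilyloxy)chroman-4-ol F6 (cis). Dess–Martin oxidation buffered with NaHCO3 then returns 36 as the 3S ketone without touching C3.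

**Further compounds**

F1 | step 8 | methyl 2-(4-ethoxy-2-oxocyclohex-3-en-1-yl)acetate | CCOC1=CC(=O)C(CC(=O)OC)CC1
F2 | step 8 | methyl 2-(2,4-dioxocyclohexyl)acetate | COC(=O)CC1CCC(=O)CC1=O
F3 | step 8 | methyl 2-(3-R*-2,4-dioxocyclohexyl)acetate | COC(=O)CC1CCC(=O)C(C/C=C(\C)CCCC(C)(C)O[Si](CC)(CC)CC)C1=O
F4 | step 8 | methyl 2-[3-R*-2,4-bis(triisopropylsilyloxy)cyclohexa-1,3-dien-1-yl]acetate | COC(=O)CC1=C(O[Si](C(C)C)(C(C)C)C(C)C)C(C/C=C(\C)CCCC(C)(C)O[Si](CC)(CC)CC)=C(O[Si](C(C)C)(C(C)C)C(C)C)CC1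
F5 | step 15 | (4R)-4-benzyl-3-[(2S)-2-Ar*-3-hydroxypropanoyl]-1,3-oxazolidin-2-one | C/C(=C\Cc1c(O[Si](C(C)C)(C(C)C)C(C)C)ccc([C@H](C(=O)N2[C@H](Cc3ccccc3)COC2=O)CO)c1O[Si](C(C)C)(C(C)C)C(C)C)CCCC(C)(C)O[Si](CC)(CC)CC
F6 | step 17 | (3S,4S)-3-Ar*-5,7-bis(triisopropylsilyloxy)chroman-4-ol | C/C(=C\Cc1c(O[Si](C(C)C)(C(C)C)C(C)C)ccc([C@H]2COc3cc(O[Si](C(C)C)(C(C)C)C(C)C)cc(O[Si](C(C)C)(C(C)C)C(C)C)c3[C@H]2O)c1O[Si](C(C)C)(C(C)C)C(C)C)CCCC(C)(C)O[Si](CC)(CC)CC
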